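**Retrosynthetic overview**
- Feature: the aza-quaternary spiro carbon C9a (bonded to N4, C1, C9 and C12) is shared by pyrrolidine ring A, azepane ring B and cyclopentane ring C, with N4 and C8 trans across the C9a–C9 bond. This bond is made while ring B is still open.
- Target 37 ⇐ C5 thiolactam ⇐ lactam ⇐ ring-closing metathesis (C7=C8, ring B last) of spiro N-but-3-enoyl amide 33 ⇐ aza-Sakurai closure of ring C (C9a–C9) from enamide 31.
- 31 ⇐ N-acylation of 1-pyrroline 29 (ring A by amine–ketone condensation) ⇐ ketone 27 ⇐ Fukuyama coupling (C1–C9a) of thioester 16 with the organozinc from iodide 25.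
- 16 (ring D) ⇐ (Z)-pentenylboration (C10–C11), Fráter–Seebach alkylation with a lactate triflate (C12–C13), lactonisation, enolate hydroxylation (C13–OH), cross-metathesis with allyltrimethylsilane.
- 25 (ring E) ⇐ L-homoserine-derived α-amino aldehyde + methyl-branched homoenolate (C18–C19). Ring order: E and D, then A, C, B.

Key step: step 16

Numbering used in all names: N4; ring A = N4, C3, C2, C1, C9a; ring B = N4, C5–C9, C9a; ring C = C9a, C9, C10 (ethyl), C11, C12; lactone ring D = C11, O, C14(=O), C13(OH)(CH3), C12; lactone ring E = C18, O, C21(=O), C20(CH3), C19, attached at C3.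

Remark on the chemistry: the cross-metathesis of step 7 is assumed to give mainly the E-allylsilane that is drawn; any Z isomer is expected to converge in step 16, where the silyl group is lost.

**Route**

Step 1
Reactants: 1 tert-butyl but-3-enoate
Product: 2 tert-butyl 3-oxopropanoate
Conditions: O3, CH2Cl2, −78 °C; PPh3, −78 °C → rt; filtered through silica and used at once
Reagents that add atoms: ozone, [O-][O+]=O
Why: Ozonolysis with reductive work-up cleaves the terminal alkene to the β-formyl ester, which is not stored because it enolises and self-condenses.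

Step 2
Reactants: 3 (3E)-penta-1,3-diene; 4 pinacolborane
Product: 5 4,4,5,5-tetramethyl-2-[(2Z)-pent-2-en-1-yl]-1,3,2-dioxaborolane
Conditions: Ni(cod)2 (2.5 mol %), PCy3 (2.5 mol %), toluene, rt
Reagents that add atoms: none
Why: Nickel-catalysed 1,4-hydroboration of the s-cis-bound diene puts boron on C1 and hydrogen on C4, so the (Z)-allylboronate is the expected isomer.

Step 3
Reactants: 2 tert-butyl 3-oxopropanoate; 5 (Z)-pent-2-enylboronate
Product: 7 tert-butyl (3R,4R)-4-ethyl-3-hydroxyhex-5-enoate, via borate ester 6 (not isolated)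
Conditions: (S)-3,3′-bis(2,4,6-triisopropylphenyl)-1,1′-binaphthyl-2,2′-diyl hydrogen phosphate (5 mol %), 4 Å MS, toluene, −30 °C; aq NaHCO3
Reagents that add atoms: none
Why: Chiral phosphoric acid-catalysed allylboration through a closed chair transition state: the (Z)-boronate gives the syn C10/C11 pair and the (S)-catalyst should direct attack to the si face of the aldehyde, setting C11 (3R) and C10 (4R).

Step 4
Reactants: 7 β-hydroxy ester; 8 ethyl (2S)-2-{[(trifluoromethyl)sulfonyl]oxy}propanoate
Product: 10 tert-butyl (2S,3S,4S)-4-methyl-5-oxo-2-[(3R)-pent-1-en-3-yl]oxolane-3-carboxylate, via alkylated hydroxy diester 9 (not isolated)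
Conditions: LiN(iPr)2 (2.2 equiv), THF, −78 → −20 °C; 8, −78 → −40 °C; AcOH; then TsOH·H2O (cat.), CH2Cl2, rt
Reagents that add atoms: none
Why: Fráter–Seebach alkylation: the lithium-chelated alkoxide enolate is alkylated at C12 anti to the C11 side chain by SN2 displacement of the triflate, and acid-catalysed lactonisation of the C11 hydroxyl onto the ethyl ester closes ring D with the C9a ester cis to the C10 arm (C12 set; the C13 configuration is erased in step 6).

Step 5
Reactants: 10 lactone tert-butyl ester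
Product: 11 (2S,3S,4S)-4-methyl-5-oxo-2-[(3R)-pent-1-en-3-yl]oxolane-3-carboxylic acid
Conditions: CF3CO2H–CH2Cl2 (1:4), 0 °C → rt
Reagents that add atoms: none
Why: Acidolysis of the tert-butyl ester (loss of isobutene) leaves the lactone and the terminal alkene untouched.

Step 6
Reactants: 11 lactone acid
Product: 12 (2S,3R,4S)-4-hydroxy-4-methyl-5-oxo-2-[(3R)-pent-1-en-3-yl]oxolane-3-carboxylic acid
Conditions: KN(SiMe3)2 (2.3 equiv), THF, −78 °C; 2-(phenylsulfonyl)-3-phenyloxaziridine, −78 °C; aq HCl
Reagents that add atoms: 2-(phenylsulfonyl)-3-phenyloxaziridine, O=S(=O)(N1OC1c1ccccc1)c1ccccc1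
Why: Enolate oxidation with an N-sulfonyloxaziridine: the carboxylate keeps C12 from enolising, and the C13 lactone enolate is hydroxylated on the face opposite to the cis C12 carboxylate and C11 side chain, setting C13 (OH trans, methyl cis to both).

Step 7
Reactants: 12 hydroxy lactone acid; 13 allyltrimethylsilane
Product: 14 (2S,3R,4S)-4-hydroxy-4-methyl-5-oxo-2-[(3R,4E)-6-(trimethylsilyl)hex-4-en-3-yl]oxolane-3-carboxylic acid
Conditions: 13 (5 equiv), Hoveyda–Grubbs second-generation catalyst (5 mol %), CH2Cl2, 40 °C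
Reagents that add atoms: none
Why: Olefin cross-metathesis of the allylic-branched vinyl group with excess allylsilane is driven by loss of ethene and should favour the E-allylsilane; the free acid and tertiary alcohol are tolerated.

Step 8
Reactants: 14 allylsilane acid; 15 ethanethiol
Product: 16 S-ethyl (2S,3R,4S)-4-hydroxy-4-methyl-5-oxo-2-[(3R,4E)-6-(trimethylsilyl)hex-4-en-3-yl]oxolane-3-carbothioate
Conditions: 15 (3 equiv), DCC, DMAP (5 mol %), CH2Cl2, 0 °C
Reagents that add atoms: none
Why: Carbodiimide (Steglich-type) thioesterification; the hindered tertiary C13 hydroxyl does not compete and the allylsilane is inert.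

Step 9
Reactants: 17 N-Fmoc-O-trityl-L-homoserine; 18 N,O-dimethylhydroxylamine hydrochloride
Product: 19 (9H-fluoren-9-yl)methyl N-[(2S)-1-[methoxy(methyl)amino]-1-oxo-4-(trityloxy)butan-2-yl]carbamate
Conditions: 1,1′-carbonyldiimidazole (1.1 equiv), CH2Cl2, 0 °C; 18, rt
Reagents that add atoms: none
Why: Acyl imidazolide formation and aminolysis give the N-methoxy-N-methylamide with no base strong enough to cleave Fmoc or epimerise C3.

Step 10
Reactants: 19 N-methoxy-N-methylamide
Product: 20 (9H-fluoren-9-yl)methyl N-[(2S)-1-oxo-4-(trityloxy)butan-2-yl]carbamate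
Conditions: LiAlH4 (1.2 equiv), THF, −40 → 0 °C; aq Rochelle salt; used crude
Reagents that add atoms: none
Why: Hydride reduction stops at the chelated tetrahedral intermediate, which releases the configurationally labile α-amino aldehyde only on work-up.

Step 11
Reactants: 20 α-amino aldehyde; 21 methyl (2R)-3-bromo-2-methylpropanoate
Product: 24 (9H-fluoren-9-yl)methyl N-[(1S)-3-hydroxy-1-[(2S,4S)-4-methyl-5-oxooxolan-2-yl]propyl]carbamate, via zinc homoenolate 22 (not isolated), via open-chain hydroxy ester 23 (not isolated)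
Conditions: 21, Zn dust (Me3SiCl/BrCH2CH2Br-activated), LiCl, THF, 45 °C; ClTi(OiPr)3, CH2Cl2, −40 °C; 20, −40 → 0 °C; aq NH4Cl; then TsOH·H2O (cat.), MeOH–CH2Cl2, rt
Reagents that add atoms: none
Why: Zinc insertion and transmetalation give a titanium homoenolate that adds to the aldehyde under chelation control (carbamate and formyl oxygen on titanium), setting C18 syn to C3, while C20 is carried in from 21; acid then closes ring E and removes the trityl ether.

Step 12
Reactants: 24 hydroxy lactone
Product: 25 (9H-fluoren-9-yl)methyl N-[(1S)-3-iodo-1-[(2S,4S)-4-methyl-5-oxooxolan-2-yl]propyl]carbamate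
Conditions: I2, PPh3, imidazole, CH2Cl2, 0 °C → rt
Reagents that add atoms: iodine, II
Why: Appel iodination of the primary alcohol proceeds under near-neutral conditions that spare the Fmoc group and the lactone.

Step 13
Reactants: 25 iodide; 16 thioester
Product: 27 Fmoc-protected γ-amino ketone (C9a ketone joining C12 of ring D to the C1–C2–C3(NHFmoc)–ring E chain; 3S,10R,11S,12R,13S,18S,20S), via organozinc iodide 26 (not isolated)
Conditions: 25 (1.6 equiv), Zn dust (I2-activated), DMF, rt; then 16, PdCl2(PPh3)2 (10 mol %), toluene, rt; aq NH4Cl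
Reagents that add atoms: none
Why: Fukuyama coupling: zinc inserts into the primary iodide and palladium-catalysed acyl transfer from the thioester forms the C1–C9a ketone under neutral conditions that leave both lactones, the carbamate, the tertiary alcohol, the allylsilane and the C12 configuration alone.

Step 14
Reactants: 27 Fmoc amino ketone
Product: 29 1-pyrroline (C9a=N4 imine carrying ring D through C12 on C9a and ring E on C3; 3S,10R,11S,12R,13S,18S,20S), via free amino ketone 28 (not isolated)
Conditions: piperidine (5 equiv), MeCN, rt, 30 min; evaporate; 4 Å MS, CH2Cl2, rt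
Reagents that add atoms: none
Why: Base-induced β-elimination of the Fmoc group frees the C3 amine, which closes ring A by condensation with the C9a ketone faster than it can attack either lactone, under non-acidic conditions that keep the allylsilane.

Step 15
Reactants: 29 1-pyrroline; 30 but-3-enoyl chloride
Product: 31 N-(but-3-enoyl) 2-pyrroline (endocyclic C9a=C1 enamide with the ring D hydroxybutanolide on C9a, the E-allylsilane arm on C11 and ring E on C3; 3S,10R,11S,12R,13S,18S,20S)
Conditions: 30 (1.5 equiv), pyridine (3 equiv), CH2Cl2, −40 → 0 °C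
Reagents that add atoms: none
Why: N-Acylation of the cyclic ketimine and loss of a C1 proton gives the endocyclic enamide, with pyridine at low temperature limiting ketene formation and double-bond migration in the acyl group (an exocyclic enamide isomer would give the same iminium ion in step 16).

Step 16
Reactants: 31 enamide
Product: 33 spiro tricyclic N-(but-3-enoyl) amine with a vinyl group on C9 (rings A, C, D and E; 3S,9R,9aS,10R,11S,12R,13S,18S,20S), via N-acyliminium triflate 32 (not isolated)
Conditions: CF3SO3H (1.2 equiv), CH2Cl2, −78 → −20 °C; aq NaHCO3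
Reagents that add atoms: none
Why: Protonation of the enamide at C1 gives the C9a N-acyliminium ion 32, which is attacked by C9, the γ-carbon of the allylsilane, with loss of the silyl group (aza-Sakurai; the closest known type is the N-acyliminium ion–allylsilane spirocyclisation of ketone-derived enamides). Ring C closes in a 5-exo-trig mode with respect to C9=C8, and the alkene emerges as the C9 vinyl group. C9a is set by attack on the iminium face anti to the C3 lactone, which allylic strain with the N-acyl group holds pseudoaxial, and this is the same face that is reached when C12–H rather than C13 lies next to the N-acyl group. C9 is set by the vinyl group pointing away from the N-acyl group and trans to the C10 ethyl group. The cis C11/C12 arrangement on ring D allows only the cis-fused bicycle, and a C12 epimer, which cannot close, should return through the enamide. The step needs enamide protonation to outrun protodesilylation, which the far higher basicity of the enamide at low temperature should secure, and the but-3-enoyl alkene is a much poorer nucleophile than the tethered allylsilane.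

Step 17
Reactants: 33 spiro diene
Product: 34 7,8-didehydro C5 lactam (ring B closed as the unsaturated azepinone; 3S,9R,9aS,10R,11S,12R,13S,18S,20S)
Conditions: second-generation Grubbs catalyst (10 mol %), 1,4-benzoquinone (20 mol %), toluene (2 mM), 80 °C
Reagents that add atoms: none
Why: Ring-closing metathesis of the two terminal alkenes forms C7=C8 and the 7-membered lactam, with benzoquinone suppressing migration of the β,γ-double bond.

Step 18
Reactants: 34 unsaturated lactam
Product: 35 saturated C5 lactam (3S,9R,9aS,10R,11S,12R,13S,18S,20S)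
Conditions: H2 (1 atm), Pd/C (10 %), EtOAc, rt
Reagents that add atoms: none
Why: Heterogeneous hydrogenation reduces the only C=C bond and creates no stereocentre.

Step 19
Reactants: 35 lactam
Product: 36 C5 thiolactam (3S,9R,9aS,10R,11S,12R,13S,18S,20S)
Conditions: Lawesson's reagent (0.6 equiv), toluene, 80 °C
Reagents that add atoms: Lawesson's reagent, COc1ccc(cc1)P1(=S)SP(=S)(S1)c1ccc(OC)cc1
Why: Thionation is selective for the tertiary lactam carbonyl over the two lactone carbonyls.

Step 20
Reactants: 36 thiolactam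
Product: 37 target CNP0260919.2 (3S,9R,9aS,10R,11S,12R,13S,18S,20S)
Conditions: Raney Ni (W-2), EtOH–THF, rt
Reagents that add atoms: none
Why: Raney nickel desulfurisation converts C=S into the C5 methylene and spares the lactones and the tertiary alcohol.

**Compound list**
1 | tert-butyl but-3-enoate | C=CCC(=O)OC(C)(C)C | starting material
2 | tert-butyl 3-oxopropanoate | O=CCC(=O)OC(C)(C)C | intermediate
3 | (3E)-penta-1,3-diene | C=C/C=C/C | starting material
4 | pinacolborane (4,4,5,5-tetramethyl-1,3,2-dioxaborolane) | [H]B1OC(C)(C)C(C)(C)O1 | starting material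
5 | 4,4,5,5-tetramethyl-2-[(2Z)-pent-2-en-1-yl]-1,3,2-dioxaborolane | CC/C=C\CB1OC(C)(C)C(C)(C)O1 | intermediate
6 | tert-butyl (3R,4R)-4-ethyl-3-[(4,4,5,5-tetramethyl-1,3,2-dioxaborolan-2-yl)oxy]hex-5-enoate | C=C[C@@H](CC)[C@H](OB1OC(C)(C)C(C)(C)O1)CC(=O)OC(C)(C)C | intermediate
7 | tert-butyl (3R,4R)-4-ethyl-3-hydroxyhex-5-enoate | C=C[C@@H](CC)[C@H](O)CC(=O)OC(C)(C)C | intermediate
8 | ethyl (2S)-2-{[(trifluoromethyl)sulfonyl]oxy}propanoate | CCOC(=O)[C@H](C)OS(=O)(=O)C(F)(F)F | starting material
9 | 1-tert-butyl 4-ethyl (2S,3S)-2-[(1S,2R)-2-ethyl-1-hydroxybut-3-en-1-yl]-3-methylbutanedioate | C=C[C@@H](CC)[C@H](O)[C@@H](C(=O)OC(C)(C)C)[C@H](C)C(=O)OCC | intermediate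
10 | tert-butyl (2S,3S,4S)-4-methyl-5-oxo-2-[(3R)-pent-1-en-3-yl]oxolane-3-carboxylate | C=C[C@@H](CC)[C@@H]1OC(=O)[C@@H](C)[C@@H]1C(=O)OC(C)(C)C | intermediate
11 | (2S,3S,4S)-4-methyl-5-oxo-2-[(3R)-pent-1-en-3-yl]oxolane-3-carboxylic acid | C=C[C@@H](CC)[C@@H]1OC(=O)[C@@H](C)[C@@H]1C(=O)O | intermediate
12 | (2S,3R,4S)-4-hydroxy-4-methyl-5-oxo-2-[(3R)-pent-1-en-3-yl]oxolane-3-carboxylic acid | C=C[C@@H](CC)[C@@H]1OC(=O)[C@@](C)(O)[C@@H]1C(=O)O | intermediate
13 | allyltrimethylsilane | C=CC[Si](C)(C)C | starting material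
14 | (2S,3R,4S)-4-hydroxy-4-methyl-5-oxo-2-[(3R,4E)-6-(trimethylsilyl)hex-4-en-3-yl]oxolane-3-carboxylic acid | C[Si](C)(C)C/C=C/[C@@H](CC)[C@@H]1OC(=O)[C@@](C)(O)[C@@H]1C(=O)O | intermediate
15 | ethanethiol | CCS | starting material
16 | S-ethyl (2S,3R,4S)-4-hydroxy-4-methyl-5-oxo-2-[(3R,4E)-6-(trimethylsilyl)hex-4-en-3-yl]oxolane-3-carbothioate | C[Si](C)(C)C/C=C/[C@@H](CC)[C@@H]1OC(=O)[C@@](C)(O)[C@@H]1C(=O)SCC | intermediate
17 | N-Fmoc-O-trityl-L-homoserine | OC(=O)[C@H](CCOC(c1ccccc1)(c1ccccc1)c1ccccc1)NC(=O)OCC1c2ccccc2-c2ccccc12 | starting material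
18 | N,O-dimethylhydroxylamine hydrochloride | CNOC.Cl | starting material
19 | (9H-fluoren-9-yl)methyl N-[(2S)-1-[methoxy(methyl)amino]-1-oxo-4-(trityloxy)butan-2-yl]carbamate | CON(C)C(=O)[C@H](CCOC(c1ccccc1)(c1ccccc1)c1ccccc1)NC(=O)OCC1c2ccccc2-c2ccccc12 | intermediate
20 | (9H-fluoren-9-yl)methyl N-[(2S)-1-oxo-4-(trityloxy)butan-2-yl]carbamate | O=C[C@H](CCOC(c1ccccc1)(c1ccccc1)c1ccccc1)NC(=O)OCC1c2ccccc2-c2ccccc12 | intermediate
21 | methyl (2R)-3-bromo-2-methylpropanoate | COC(=O)[C@@H](C)CBr | starting material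
22 | bromo[(2R)-3-methoxy-2-methyl-3-oxopropyl]zinc | COC(=O)[C@@H](C)C[Zn]Br | intermediate
23 | methyl (2S,4S,5S)-5-{[(9H-fluoren-9-ylmethoxy)carbonyl]amino}-4-hydroxy-2-methyl-7-(trityloxy)heptanoate | COC(=O)[C@@H](C)C[C@H](O)[C@H](CCOC(c1ccccc1)(c1ccccc1)c1ccccc1)NC(=O)OCC1c2ccccc2-c2ccccc12 | intermediate
24 | (9H-fluoren-9-yl)methyl N-[(1S)-3-hydroxy-1-[(2S,4S)-4-methyl-5-oxooxolan-2-yl]propyl]carbamate | O=C1O[C@@H](C[C@@H]1C)[C@H](CCO)NC(=O)OCC1c2ccccc2-c2ccccc12 | intermediate
25 | (9H-fluoren-9-yl)methyl N-[(1S)-3-iodo-1-[(2S,4S)-4-methyl-5-oxooxolan-2-yl]propyl]carbamate | O=C1O[C@@H](C[C@@H]1C)[C@H](CCI)NC(=O)OCC1c2ccccc2-c2ccccc12 | intermediate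
26 | organozinc iodide of 25 (C1–ZnI) | O=C1O[C@@H](C[C@@H]1C)[C@H](CC[Zn]I)NC(=O)OCC1c2ccccc2-c2ccccc12 | intermediate
27 | Fmoc-protected γ-amino ketone, C9a ketone (3S,10R,11S,12R,13S,18S,20S) | C[Si](C)(C)C/C=C/[C@@H](CC)[C@@H]1OC(=O)[C@@](C)(O)[C@@H]1C(=O)CC[C@H](NC(=O)OCC2c3ccccc3-c3ccccc23)[C@@H]2C[C@H](C)C(=O)O2 | intermediate
28 | free γ-amino ketone (3S,10R,11S,12R,13S,18S,20S) | C[Si](C)(C)C/C=C/[C@@H](CC)[C@@H]1OC(=O)[C@@](C)(O)[C@@H]1C(=O)CC[C@H](N)[C@@H]2C[C@H](C)C(=O)O2 | intermediate
29 | 1-pyrroline with ring D on C9a and ring E on C3 (3S,10R,11S,12R,13S,18S,20S) | C[Si](C)(C)C/C=C/[C@@H](CC)[C@@H]1OC(=O)[C@@](C)(O)[C@@H]1C2=N[C@@H](CC2)[C@@H]3C[C@H](C)C(=O)O3 | intermediate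
30 | but-3-enoyl chloride | C=CCC(=O)Cl | starting material
31 | N-(but-3-enoyl) 2-pyrroline with hydroxybutanolide allylsilane arm (3S,10R,11S,12R,13S,18S,20S) | C[Si](C)(C)C/C=C/[C@@H](CC)[C@@H]1OC(=O)[C@@](C)(O)[C@@H]1C2=CC[C@@H]([C@@H]3C[C@H](C)C(=O)O3)N2C(=O)CC=C | intermediate
32 | C9a N-acyliminium trifluoromethanesulfonate of 31 | C[Si](C)(C)C/C=C/[C@@H](CC)[C@@H]1OC(=O)[C@@](C)(O)[C@@H]1C2=[N+](C(=O)CC=C)[C@@H](CC2)[C@@H]3C[C@H](C)C(=O)O3.[O-]S(=O)(=O)C(F)(F)F | intermediate
33 | spiro tricyclic N-(but-3-enoyl) amine with C9 vinyl (3S,9R,9aS,10R,11S,12R,13S,18S,20S) | CC[C@H]1[C@@H]2OC(=O)[C@@](C)(O)[C@@H]2[C@]2(CC[C@@H]([C@@H]3C[C@H](C)C(=O)O3)N2C(=O)CC=C)[C@@H]1C=C | intermediate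
34 | 7,8-didehydro C5 lactam, rings A–E (3S,9R,9aS,10R,11S,12R,13S,18S,20S) | CC[C@H]1[C@@H]2OC(=O)[C@@](C)(O)[C@@H]2[C@@]23CC[C@@H]([C@@H]4C[C@H](C)C(=O)O4)N2C(=O)C/C=C\[C@H]13 | intermediate
35 | C5 lactam (3S,9R,9aS,10R,11S,12R,13S,18S,20S) | CC[C@H]1[C@@H]2OC(=O)[C@@](C)(O)[C@@H]2[C@@]23CC[C@@H]([C@@H]4C[C@H](C)C(=O)O4)N2C(=O)CCC[C@H]13 | intermediate
36 | C5 thiolactam (3S,9R,9aS,10R,11S,12R,13S,18S,20S) | CC[C@H]1[C@@H]2OC(=O)[C@@](C)(O)[C@@H]2[C@@]23CC[C@@H]([C@@H]4C[C@H](C)C(=O)O4)N2C(=S)CCC[C@H]13 | intermediate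
37 | CNP0260919.2 (3S,9R,9aS,10R,11S,12R,13S,18S,20S) | CC[C@H]1[C@@H]2OC(=O)[C@@](C)(O)[C@@H]2[C@@]23CC[C@@H]([C@@H]4C[C@H](C)C(=O)O4)N2CCCC[C@H]13 | target

**Step count and risks**

Total step count: 20. Longest linear sequence: 15 steps (steps 1, 3–8 and 13–20).

Steps most likely to fail:

1. Step 16. The allylsilane may be protodesilylated by the strong acid before the C9a–C9 bond forms, and face control may be lost if the C12 epimers of the iminium ion do not interconvert. The fallback sets out from pyrroline 29 and leaves out enamide 31. Imine 29 is treated with but-3-enoyl chloride 30 in CH2Cl2 at −78 °C without base, so that N-acylation itself gives the N-acyliminium chloride F1. This ion is trapped by the tethered allylsilane with loss of chlorotrimethylsilane, and no protic acid is present. The route is rejoined at 33.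

2. Step 4. The basic dianion may eliminate the secondary triflate or attack its ester carbonyl, so that the C12–C13 bond is not formed. The fallback sets out from 7. The same dianion is added to the ketone carbonyl of ethyl pyruvate (aldol addition in place of alkylation) to give the aldol adduct F2, which is lactonised under acid to the hydroxy lactone tert-butyl ester F3. C13 is then set in the addition and not by enolate oxidation, so its sense would have to be established and the C13 epimers separated. Acidolysis of F3 gives 12, where the route is rejoined; steps 5 and 6 are left out.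

3. Step 3. The β-formyl ester 2 may enolise and self-condense under the acid catalyst, and this small aliphatic aldehyde may be discriminated poorly by the catalyst. The fallback sets out from boronate 5, which is added under the same catalysis to the stable aldehyde 3-[(4-methoxybenzyl)oxy]propanal to give the homoallylic alcohol F4. Oxidative removal of the 4-methoxybenzyl group (DDQ, CH2Cl2–H2O) gives the diol F5. Selective oxidation of the primary alcohol (TEMPO, PhI(OAc)2, MeCN–H2O) gives the hydroxy acid F6. Esterification with N,N-dimethylformamide di-tert-butyl acetal (toluene, 80 °C) gives 7, where the route is rejoined.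

Further compounds
F1 | step 16 | C9a N-acyliminium chloride from 29 and 30 | C[Si](C)(C)C/C=C/[C@@H](CC)[C@@H]1OC(=O)[C@@](C)(O)[C@@H]1C2=[N+](C(=O)CC=C)[C@@H](CC2)[C@@H]3C[C@H](C)C(=O)O3.[Cl-]
F2 | step 4 | 1-tert-butyl 4-ethyl (2R,3S)-2-[(1S,2R)-2-ethyl-1-hydroxybut-3-en-1-yl]-3-hydroxy-3-methylbutanedioate | C=C[C@@H](CC)[C@H](O)[C@@H](C(=O)OC(C)(C)C)[C@](C)(O)C(=O)OCC
F3 | step 4 | tert-butyl (2S,3R,4S)-4-hydroxy-4-methyl-5-oxo-2-[(3R)-pent-1-en-3-yl]oxolane-3-carboxylate | C=C[C@@H](CC)[C@@H]1OC(=O)[C@@](C)(O)[C@@H]1C(=O)OC(C)(C)C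
F4 | step 3 | (3R,4R)-4-ethyl-1-[(4-methoxyphenyl)methoxy]hex-5-en-3-ol | C=C[C@@H](CC)[C@H](O)CCOCc1ccc(OC)cc1
F5 | step 3 | (3R,4R)-4-ethylhex-5-ene-1,3-diol | C=C[C@@H](CC)[C@H](O)CCO
F6 | step 3 | (3R,4R)-4-ethyl-3-hydroxyhex-5-enoic acid | C=C[C@@H](CC)[C@H](O)CC(=O)O
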